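Remark on the chemistry: all positions carry the guaiane numbering of the target (C1–C11); β is the face of the seven-membered ring that holds the C10 methyl in the target, α the face of the C1 hydroxyl. Compounds 7 and 17 are carried as epimer mixtures at a centre that later becomes planar, and 16 as an E/Z mixture.

## Structural features

The target is a guaiane: a cyclopentenone (C1–C5, ketone at C3, methyl at C4, C4=C5) fused along C1–C5 to a cycloheptane (C5–C10 and C1), with a 2-acetoxypropan-2-yl group (C11) on C7. Five stereocentres lie on the seven-membered ring: the tertiary carbinol C1 (OH α) next to C10 (methyl β, trans to that OH), and the contiguous all-cis triad C6 (OH β), C7 (side chain β) and C8 (angeloyloxy β). The fragile parts are the tertiary allylic β-hydroxy enone (retro-aldol, ionisation at C1), the allylic C6 hydroxyl, the tertiary acetate, and the (Z)-angelate, which isomerises to the tiglate and does not survive hydride reagents. The real difficulty is placing five stereocentres, one a fully substituted ring-fusion carbinol, on a flexible seven-membered ring while telling four oxygen functions apart (two free hydroxyls, two different esters). The key step uses the fact that O–C1, C10 with its methyl, C9 and C8 are a latent 3-methylfuran and that C5–C6(O)–C7 is an oxyallyl unit; joined through the tether C2–C3–C4 they give both rings in one [4+3] event. The furan oxygen stays as a C1–O–C8 bridge, which makes the seven-membered ring rigid so that C6, C7 and C10 can be set relative to C1. C4 and C5, the only ring carbons that end up sp2, are free to carry the controlling stereocentre and the ring-fusion hydrogen during the route.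

## Logic of the disconnections

**32 ⇒ 30.** Only the C4=C5 π bond is removed. C4 and C5 have no configuration in 32, so in 30 they can be sp3: C4 carries the centre that steers the key step and C5 the ring-fusion hydrogen. The gain is that no unsaturation has to pass through the hydride and aluminium steps. The demand is a desaturation of 30 that enolises C3 toward C4 and not toward C2, where the C1 oxygen could be lost.

**30 ⇒ 29 ⇒ 28 ⇒ 27 ⇒ 24 + 25.** The C11–O acetyl and C8–O angeloyl ester bonds are cut, a silyl group is placed on the C6 oxygen and the C3 ketone is masked. Esters cannot survive the hydride, aluminium and peroxide steps, so they come last, the angelate from 25. The gain is 24, which bears only hydroxyls and one ketal. The demands are acylation of 24 at C8 and not at C6, blocking of the C6 hydroxyl while the tertiary C11 hydroxyl of 28 is acetylated, and no reaction at the C1 hydroxyl.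

**24 ⇒ 23 ⇒ 21.** The C8–O bond is replaced by C8–Si, then the C8–Si and C9–H bonds are cut to leave C8=C9. The C8 oxygen is on the same face as the C6 oxygen, so it can be delivered from C6–O through silicon. The gain is one stereocentre fewer and an alkene that can come from a bridged ether. The demands are silylation of the secondary C6 hydroxyl of 21 beside the tertiary C1 hydroxyl, a 5-exo hydrosilylation and retention in the oxidation.

**21 ⇒ 20 ⇒ 19.** The C10–H bond is removed and the C1 oxygen is reconnected to C8; then the C6–H bond is removed to give the ketone. The C1–O–C8 bridge of 19 is a rigid template with one open face. The gain is that C1, C6 and C10 depend on a single element and that 19 is a [4+3] adduct. The demands are hydride addition at C6 and H–Al addition across C9=C10 from the bridge face, with aluminium on C9 so that elimination breaks C8–O and not C1–O.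

**19 ⇒ 17.** The C1–C5 and C7–C8 bonds are cut (key disconnection). Two rings and four stereocentres (C1, C5, C7, C8) disappear, and an open chain with one stereocentre remains. The demands are a W-shaped cation, a compact approach and facial control by C4.

**17 ⇒ 16 ⇒ 15.** The C5–Cl bond and both O–Si bonds are cut. The chlorine has to go to one side of an unsymmetrical dialkyl ketone in the presence of an electron-rich furan; the free C11 hydroxyl of 15 directs enolisation to C5, and 16 fixes that choice. The gain is that regiochemistry is decided by structure and the C11 protecting group arrives with the same reagent. The demands are α' selectivity in the enolisation and chlorination of the enol ether faster than of the furan.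

**15 ⇒ 11 + 13.** The C5–C6 bond is cut. 13 brings C6, C7 and C11 with both methyls and the oxygen in place, so the union is convergent. The demand is a single addition of the organolithium made from 11 to the amide, with the hydroxyl of 13 masked as its alkoxide.

**11 ⇒ 10 ⇒ 9 ⇒ 8 ⇒ 7 ⇒ 4 + 6.** The C–I bond, the silyl ether, the ketal, then a C2–S bond (sulfone reinstated) and finally the C2–C3 bond are cut. 6 brings C3, C4 and C5 with the C4 configuration; 4 brings the furan with C2 as a clean carbon nucleophile. The demand is no epimerisation at C4 during acylation, desulfonylation and ketalisation.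

**4 ⇒ 2 ⇒ 1; 6 ⇒ 5; 13 ⇒ 12.** Functional-group changes lead to the commercial compounds 1, 5 and 12.

## Other disconnections considered

**Alternative 1:** The cut is C1–C5, with C5 rejoined to C10, which leads back to a cross-conjugated decalin dienone A1 (eudesmane skeleton; C6 silyl ether, C8 and C11 acetates). Forward, irradiation of A1 near 350 nm in acetic acid would pass through the bicyclo[3.1.0] zwitterion and its acid-induced cleavage to the hydroazulenone A2, with hydrogen on C1 and acetate on C10.
- In its favour: C6, C7, C8 and C10 would be set on a chair cyclohexane, where control is more predictable than on a cycloheptane. The enone arrives with the skeleton, so no late desaturation is needed; on this point it is better than the chosen plan.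
- Against it here: A2 has oxygen on C10 and hydrogen on C1, the reverse of the target. Correcting this means losing the C10 acetate and adding H and OH cis across a tetrasubstituted C1–C10 double bond, with oxygen at C1 on the α face and the enone untouched; no reliable method is evident. The angelate cannot be present during irradiation, so the C8 acetate must be exchanged later, and a C6 oxygen γ to the dienone is prone to elimination.
- Comparison: structurally the chosen plan takes the C1 oxygen directly from the furan, while this one must move it. Mechanistically both key steps pass through oxyallyl-type zwitterions of well-known classes (equal). In step economy the photoreaction equals the cycloaddition as a skeleton-forming step, but the oxygen transposition and acyl exchange would make the whole sequence longer.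

**Alternative 2:** The cuts are C6–C7 and C9–C10: the cyclopentane diene A3 (exocyclic methylene C5=C6, ethylidene C1=C10) is joined to the siloxy vinyldiazoacetate A4. Forward, Rh2(PTAD)4, as whichever enantiomer leads to the 10S product, would give a vinylcarbenoid that cyclopropanates the methylene; Cope rearrangement of the cis-divinylcyclopropane would give the cycloheptadiene A5.
- In its favour: it is convergent and the absolute configuration comes from a catalyst, not from a stoichiometric centre that is later destroyed; on this point it is better than the chosen plan. Two C–C bonds form in one step (equal to the chosen key step). A5 already has the C8 oxygen and, in the C7 ester, a direct precursor of C11.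
- Against it here: A5 has no oxygen at C1 or C6. The C1=C5 double bond would have to become C1–OH with C4=C5, C6 would have to be oxidised, and C6, C7 and C8 would be set afterwards on a flexible ring. Four of the five stereocentres are left for later, whereas the chosen adduct fixes or templates all five. The resident C4 centre of A3 may oppose the catalyst, and A3 is prone to double-bond migration.
- Comparison: the fragments are short, but the oxidation-level and stereochemical repairs after A5 would exceed the nine steps that follow the chosen key step.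

**Alternative 3:** The cut is C1–C2, made after unmasking a furan: the cyclohepta[b]furan A6 (C6 silyl ether, C8 silyl ether, C11 acetate, C10 methyl in place) is the precursor. Forward, m-CPBA would open the furan to the cis-enedione A7, and mild base would add the C2 enolate of the methyl ketone to the C1 ketone to give A8.
- In its favour: the complete 1-hydroxy-4-en-3-one array appears in one late operation, with no bridge opening, no desaturation and no hydride after the C11 acetate is in place; as an end-game it is better than the chosen plan. Both plans use a furan as latent functionality (equal).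
- Against it here: C1 would be set by aldol equilibrium, and nothing guarantees that the favoured epimer has the hydroxyl trans to the C10 methyl; the chosen plan fixes C1 stereospecifically in the cycloaddition (better). The problem is moved to A6, a cycloheptane with four stereocentres fused to a tetrasubstituted furan, for which this cut offers no ring-forming step. A7 can isomerise to the trans enedione, which cannot cyclise.
- Comparison: the last steps would be fewer, but the route to A6 would probably be as long as the whole chosen sequence to 24, so no overall gain is expected.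

Key step: step 13

## Steps

Step 1
Reactants: 1 methyl 3-methylfuran-2-carboxylate
Product: 2 (3-methylfuran-2-yl)methanol
Conditions: LiAlH4, Et2O, 0 °C
Reagents that add atoms: none
Why: Hydride reduction of an aromatic ester to the primary alcohol; the dialkylfuran is inert to LiAlH4.

Step 2
Reactants: 2 (3-methylfuran-2-yl)methanol
Product: 4 3-methyl-2-[(phenylsulfonyl)methyl]furan, via 2-(chloromethyl)-3-methylfuran 3 (not isolated)
Conditions: SOCl2, pyridine, Et2O, –10 °C; then PhSO2Na, Bu4NI (cat.), DMF, rt
Reagents that add atoms: thionyl chloride, O=S(Cl)Cl (chlorine of 3 only); sodium benzenesulfinate, [Na+].[O-]S(=O)c1ccccc1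
Why: The labile furfuryl chloride is used at once in an SN2 S-alkylation of the sulfinate; the sulfone makes the furylmethyl carbon a stable carbon nucleophile and avoids furfuryl organometallics, which react through the ring.

Step 3
Reactants: 5 methyl (S)-3-hydroxy-2-methylpropanoate
Product: 6 methyl (S)-3-(tert-butyldimethylsilyloxy)-2-methylpropanoate
Conditions: t-BuMe2SiCl, imidazole, CH2Cl2, rt
Reagents that add atoms: tert-butyldimethylsilyl chloride, CC(C)(C)[Si](C)(C)Cl
Why: Standard silylation; it blocks the β-hydroxyl so that the later β-oxygenated ketone cannot lose water or formaldehyde.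

Step 4
Reactants: 4 3-methyl-2-[(phenylsulfonyl)methyl]furan (2.2 equiv); 6 methyl (S)-3-(tert-butyldimethylsilyloxy)-2-methylpropanoate
Product: 7 (3S)-4-(tert-butyldimethylsilyloxy)-3-methyl-1-(3-methylfuran-2-yl)-1-(phenylsulfonyl)butan-2-one (both C1 epimers)
Conditions: n-BuLi, THF, –78 °C; then 6, –78 → –20 °C; aq. NH4Cl
Reagents that add atoms: none
Why: Claisen-type acylation of an α-sulfonyl carbanion by an ester forms C2–C3; the second equivalent of carbanion deprotonates the product between sulfone and carbonyl, which stops over-addition and keeps the C4 centre from epimerising.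

Step 5
Reactants: 7 the β-keto sulfone
Product: 8 (3S)-4-(tert-butyldimethylsilyloxy)-3-methyl-1-(3-methylfuran-2-yl)butan-2-one
Conditions: SmI2, THF/MeOH, –78 °C
Reagents that add atoms: none
Why: Reductive desulfonylation of a β-keto sulfone by electron transfer; the samarium enolate is protonated at C2, so C4 is not touched.

Step 6
Reactants: 8 the furylmethyl ketone
Product: 9 2-[(2S)-1-(tert-butyldimethylsilyloxy)propan-2-yl]-2-[(3-methylfuran-2-yl)methyl]-1,3-dioxolane
Conditions: (Me3SiOCH2)2, Me3SiOTf (5 mol %), CH2Cl2, –78 → –20 °C; pyridine quench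
Reagents that add atoms: 1,2-bis(trimethylsilyloxy)ethane, C[Si](C)(C)OCCO[Si](C)(C)C
Why: Aprotic silyl-transfer ketalisation at low temperature masks C3 without enolisation toward C4; the dioxolane later keeps the 1,4-dicarbonyl from trapping the cation and adds a gem-disubstituent effect to the tether.

Step 7
Reactants: 9 the silyl ether ketal
Product: 10 (2S)-2-{2-[(3-methylfuran-2-yl)methyl]-1,3-dioxolan-2-yl}propan-1-ol
Conditions: Bu4NF, THF, 0 °C → rt
Reagents that add atoms: none
Why: Fluoride cleavage of a primary silyl ether; ketal and furan are inert.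

Step 8
Reactants: 10 the primary alcohol
Product: 11 2-[(2R)-1-iodopropan-2-yl]-2-[(3-methylfuran-2-yl)methyl]-1,3-dioxolane (same spatial arrangement as 10; the descriptor changes because of iodine)
Conditions: I2, PPh3, imidazole, CH2Cl2, 0 °C → rt
Reagents that add atoms: iodine, II
Why: Appel-type iodination through the alkoxyphosphonium salt (SN2 at the primary carbon); imidazole buffers the medium so that ketal and furan survive.

Step 9
Reactants: 12 ethyl 3-hydroxy-3-methylbutanoate
Product: 13 3-hydroxy-N-methoxy-N,3-dimethylbutanamide
Conditions: MeNHOMe·HCl, i-PrMgCl, THF, –20 → 0 °C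
Reagents that add atoms: N,O-dimethylhydroxylamine hydrochloride, CNOC.Cl
Why: Direct aminolysis of the ester by the magnesium amide (Weinreb amide synthesis); the tertiary hydroxyl is carried as its magnesium alkoxide.

Step 10
Reactants: 11 the iodide; 13 the hydroxy Weinreb amide
Product: 15 (6S)-2-hydroxy-2-methyl-6-{2-[(3-methylfuran-2-yl)methyl]-1,3-dioxolan-2-yl}heptan-4-one, via primary alkyllithium 14 (not isolated)
Conditions: 11, t-BuLi (2.1 equiv), Et2O/pentane, –78 °C; then 13 pre-treated with i-PrMgCl (1.0 equiv) in THF, –78 → 0 °C; aq. NH4Cl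
Reagents that add atoms: tert-butyllithium, [Li]C(C)(C)C (lithium of 14 only)
Why: Iodine–lithium exchange on a primary iodide is faster than any attack on furan or ketal, and the alkyllithium adds once to the Weinreb amide through the chelated tetrahedral intermediate (Weinreb ketone synthesis), forming C5–C6; the hydroxyl of 13 is masked as alkoxide so that no organolithium is wasted.

Step 11
Reactants: 15 the β-hydroxy ketone
Product: 16 (6S)-2-methyl-6-{2-[(3-methylfuran-2-yl)methyl]-1,3-dioxolan-2-yl}-2,4-bis(triethylsilyloxy)hept-4-ene (E/Z mixture)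
Conditions: LiN(i-Pr)2 (2.5 equiv), THF, –78 °C (inverse addition); then Et3SiCl, Et3N, –78 °C → rt
Reagents that add atoms: chlorotriethylsilane, CC[Si](Cl)(CC)CC
Why: The lithium alkoxide formed first disfavours a second negative charge on the neighbouring methylene, so kinetic enolisation of the β-hydroxy ketone goes to the α' carbon C5 (dianion formation); silylation of both oxygens fixes this regiochemistry as the enol ether and protects the C11 oxygen in the same operation.

Step 12
Reactants: 16 the bis-silyl enol ether
Product: 17 (5RS,6R)-5-chloro-2-methyl-6-{2-[(3-methylfuran-2-yl)methyl]-1,3-dioxolan-2-yl}-2-(triethylsilyloxy)heptan-4-one (furan-tethered α-chloro ketone; both C5 epimers)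
Conditions: N-chlorosuccinimide (1.05 equiv), NaHCO3, THF, –78 → 0 °C
Reagents that add atoms: N-chlorosuccinimide, O=C1CCC(=O)N1Cl
Why: Electrophilic chlorination of a silyl enol ether puts chlorine only on C5; the enol ether is far more nucleophilic than the dialkylfuran, so one equivalent at low temperature should spare the ring, and both C5 epimers are usable.

Step 13
Reactants: 17 the furan-tethered α-chloro ketone
Product: 19 (4βH,5αH,7αH)-1α,8α-epoxy-3,3-(ethylenedioxy)-11-(triethylsilyloxy)guai-9-en-6-one (oxygen-bridged tricyclic ketone), via W-shaped oxyallyl cation 18 (not isolated)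
Conditions: Et3N (3 equiv), CF3CH2OH (0.02 M), 0 °C → rt
Reagents that add atoms: none
Why: Et3N removes a C7 proton from either C5 epimer of 17 in the ionising, weakly nucleophilic alcohol, and the enol(ate) expels chloride from C5 to give the 2-oxidoallyl cation 18, in which the C11 group and the C4 branch both lie cis to oxygen (W shape). The cation adds across furan carbons C1 and C8 in an intramolecular [4+3] cycloaddition (4π furan, 2π allyl cation), the established reaction type of oxyallyl cations from α-halo ketones with tethered furans. The seven-membered ring closes by the cycloaddition itself (bonds C1–C5 and C7–C8, the furan oxygen remaining as the C1–O–C8 bridge), and the cyclopentane closes in the same event as a five-membered annulation because the tether C2–C3–C4 links the cation terminus C5 to furan carbon C1. C1 and C8 are set by suprafacial addition to the furan (bridge on one face), C5 by the tether (C5–H syn to the bridge), and C7 by the W geometry together with the compact, boat-like approach, which leaves the C11 group pseudo-equatorial and anti to the bridge. The absolute sense comes from C4: to avoid A(1,3) strain with the oxygen-bearing C6 its hydrogen lies near the cation plane, the tether carbon C3 points to the furan and the methyl to the opposite side, so the furan reaches only one face of C5. The step needs exactly these two selectivities, C7 anti to the bridge and one enantiomeric series; the bulk of the C11 group (W cation) and the C4 centre taken from 5 secure them, and the enantiomer of 5 is equally available if the facial preference proves to be the reverse. High dilution and the non-nucleophilic alcohol are chosen to suppress Favorskii rearrangement and solvent capture of 18.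

Step 14
Reactants: 19 the oxygen-bridged tricyclic ketone
Product: 20 (4βH,5αH,7αH)-1α,8α-epoxy-3,3-(ethylenedioxy)-11-(triethylsilyloxy)guai-9-en-6β-ol
Conditions: Li[HB(s-Bu)3], THF, –78 → –20 °C; H2O
Reagents that add atoms: none
Why: Hydride reduction of a bicyclo[3.2.1]octan-3-one: the endo face is shielded by the C9=C10 bridge, so the bulky hydride enters from the face of the oxygen bridge and the new hydroxyl is axial and anti to the bridge (C6 β).

Step 15
Reactants: 20 the bridged alcohol
Product: 21 (4βH,5αH,7αH,10αH)-3,3-(ethylenedioxy)-11-(triethylsilyloxy)guai-8-ene-1α,6β-diol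
Conditions: Ni(cod)2 (10 mol %), PPh3 (20 mol %), i-Bu2AlH (3.5 equiv, slow addition), toluene, rt; then 60 °C; aq. potassium sodium tartrate
Reagents that add atoms: none
Why: Nickel-catalysed hydroalumination of an oxabicyclic alkene followed by β-alkoxide elimination: H–Al adds from the exo (bridge) face with aluminium on the less substituted C9 and hydrogen on C10, which sets C10 (H α, methyl β); syn elimination of the C8–O bond from C9–Al then opens the bridge and leaves the C8=C9 alkene and the tertiary C1 alkoxide.

Step 16
Reactants: 21 the cycloheptene diol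
Product: 23 (4βH,5αH,7αH,10αH)-3,3-(ethylenedioxy)-6β-O,8β-C-(dimethylsilanediyl)-11-(triethylsilyloxy)guaian-1α-ol (oxasilolane through C6–O–Si–C8), via C6 dimethylsilyl ether 22 (not isolated)
Conditions: (HMe2Si)2NH, THF, rt → 40 °C; evaporate; Pt2[(CH2=CHMe2Si)2O]3 (1 mol %), toluene, 50 °C
Reagents that add atoms: 1,1,3,3-tetramethyldisilazane, C[SiH](C)N[SiH](C)C
Why: The disilazane silylates the secondary C6 hydroxyl in preference to the hindered tertiary C1 hydroxyl; platinum-catalysed intramolecular hydrosilylation of the homoallylic silyl ether then closes the five-membered oxasilolane (5-exo), so silicon is delivered to C8 on the face of the C6 oxygen (β) and hydrogen goes to C9.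

Step 17
Reactants: 23 the oxasilolane
Product: 24 (4βH,5αH,7αH,8αH,10αH)-3,3-(ethylenedioxy)guaiane-1α,6β,8β,11-tetraol
Conditions: 30 % H2O2, KHCO3, Bu4NF, THF/MeOH, 40 °C
Reagents that add atoms: hydrogen peroxide, OO
Why: Tamao oxidation turns the C8–Si bond into C8–OH with retention (carbon migrates from silicon to oxygen in the silyl peroxide), giving the β-hydroxyl; the fluoride also removes the tertiary triethylsilyl ether, which frees C11–OH for the later acetylation.

Step 18
Reactants: 24 the tetraol; 25 angelic acid
Product: 27 8-O-angelate of 24 [(4βH,5αH,7αH,10αH)-8β-angeloyloxy-3,3-(ethylenedioxy)guaiane-1α,6β,11-triol], via angelic 2,4,6-trichlorobenzoic anhydride 26 (not isolated)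
Conditions: 25, 2,4,6-Cl3C6H2COCl, Et3N, toluene, rt; then 24, 75 °C
Reagents that add atoms: 2,4,6-trichlorobenzoyl chloride, O=C(Cl)c1c(Cl)cc(Cl)cc1Cl (aroyl group of 26 only)
Why: Yamaguchi esterification through the mixed anhydride, run without a nucleophilic pyridine catalyst to keep the (Z)-geometry; of the two secondary hydroxyls the C8 one (next to a methylene) is less hindered than the C6 one (between two methines), the tertiary hydroxyls do not react, and any acyl migration within the cis-1,3-diol should also favour C8.

Step 19
Reactants: 27 the C8 angelate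
Product: 28 6-O-triethylsilyl ether of 27
Conditions: Et3SiCl, imidazole, DMF, 0 °C → rt
Reagents that add atoms: chlorotriethylsilane, CC[Si](Cl)(CC)CC
Why: Silyl chloride with imidazole silylates the remaining secondary hydroxyl (C6) and leaves tertiary hydroxyls, so that C11–OH can be acetylated alone in the next step.

Step 20
Reactants: 28 the C6 silyl ether
Product: 29 11-O-acetate of 28
Conditions: Ac2O, 4-(dimethylamino)pyridine, Et3N, CH2Cl2, 35 °C
Reagents that add atoms: acetic anhydride, CC(=O)OC(C)=O
Why: Acylpyridinium-mediated acetylation reaches the open-chain dimethylcarbinol; the ring-fusion C1 hydroxyl, flanked by C2, C5 and C10, is much more hindered and should stay free.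

Step 21
Reactants: 29 the fully acylated ketal
Product: 30 (4βH,5αH,7αH,10αH)-11-acetoxy-8β-angeloyloxy-1α,6β-dihydroxyguaian-3-one
Conditions: TsOH·H2O (0.2 equiv), THF/H2O, rt
Reagents that add atoms: water, O
Why: Mild aqueous acid hydrolyses the dioxolane and the secondary triethylsilyl ether together; the esters and the not yet allylic tertiary alcohol tolerate it, and any epimerisation at C4 is without consequence.

Step 22
Reactants: 30 the saturated hydroxy ketone
Product: 32 11-acetoxy-8β-angeloyloxy-1α,6β-dihydroxy-10αH-guai-4-en-3-one (target), via tris(trimethylsilyl) enol ether 31 (not isolated)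
Conditions: Me3SiOTf, Et3N, CH2Cl2, 0 °C → rt; evaporate; Pd(OAc)2 (1.1 equiv), MeCN, rt → 40 °C; then citric acid, MeOH, 0 °C
Reagents that add atoms: trimethylsilyl trifluoromethanesulfonate, C[Si](C)(C)OS(=O)(=O)C(F)(F)F (silyl groups of 31 only)
Why: Saegusa–Ito oxidation: soft enolisation should favour the more substituted C3=C4 silyl enol ether (the C2 side is neopentylic) and masks both hydroxyls as trimethylsilyl ethers in passing; the palladium enolate formed on the convex face loses the syn C5–H to give the C4=C5 enone, and mild acid then removes the silyl ethers; no stereocentre is made and C4 and C5 lose theirs.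

## Compound list

1 | methyl 3-methylfuran-2-carboxylate | COC(=O)c1occc1C | starting material
2 | (3-methylfuran-2-yl)methanol | Cc1ccoc1CO | intermediate
3 | 2-(chloromethyl)-3-methylfuran | Cc1ccoc1CCl | intermediate
4 | 3-methyl-2-[(phenylsulfonyl)methyl]furan | Cc1ccoc1CS(=O)(=O)c2ccccc2 | intermediate
5 | methyl (S)-3-hydroxy-2-methylpropanoate | COC(=O)[C@@H](C)CO | starting material
6 | methyl (S)-3-(tert-butyldimethylsilyloxy)-2-methylpropanoate | COC(=O)[C@@H](C)CO[Si](C)(C)C(C)(C)C | intermediate
7 | (3S)-4-(tert-butyldimethylsilyloxy)-3-methyl-1-(3-methylfuran-2-yl)-1-(phenylsulfonyl)butan-2-one, both C1 epimers | Cc1ccoc1C(S(=O)(=O)c2ccccc2)C(=O)[C@@H](C)CO[Si](C)(C)C(C)(C)C | intermediate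
8 | (3S)-4-(tert-butyldimethylsilyloxy)-3-methyl-1-(3-methylfuran-2-yl)butan-2-one | Cc1ccoc1CC(=O)[C@@H](C)CO[Si](C)(C)C(C)(C)C | intermediate
9 | 2-[(2S)-1-(tert-butyldimethylsilyloxy)propan-2-yl]-2-[(3-methylfuran-2-yl)methyl]-1,3-dioxolane | Cc1ccoc1CC2(OCCO2)[C@@H](C)CO[Si](C)(C)C(C)(C)C | intermediate
10 | (2S)-2-{2-[(3-methylfuran-2-yl)methyl]-1,3-dioxolan-2-yl}propan-1-ol | Cc1ccoc1CC2(OCCO2)[C@@H](C)CO | intermediate
11 | 2-[(2R)-1-iodopropan-2-yl]-2-[(3-methylfuran-2-yl)methyl]-1,3-dioxolane | Cc1ccoc1CC2(OCCO2)[C@@H](C)CI | intermediate
12 | ethyl 3-hydroxy-3-methylbutanoate | CCOC(=O)CC(C)(C)O | starting material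
13 | 3-hydroxy-N-methoxy-N,3-dimethylbutanamide | CON(C)C(=O)CC(C)(C)O | intermediate
14 | [(2S)-2-{2-[(3-methylfuran-2-yl)methyl]-1,3-dioxolan-2-yl}propyl]lithium | Cc1ccoc1CC2(OCCO2)[C@@H](C)C[Li] | intermediate
15 | (6S)-2-hydroxy-2-methyl-6-{2-[(3-methylfuran-2-yl)methyl]-1,3-dioxolan-2-yl}heptan-4-one | Cc1ccoc1CC2(OCCO2)[C@@H](C)CC(=O)CC(C)(C)O | intermediate
16 | (6S)-2-methyl-6-{2-[(3-methylfuran-2-yl)methyl]-1,3-dioxolan-2-yl}-2,4-bis(triethylsilyloxy)hept-4-ene, E/Z mixture | Cc1ccoc1CC2(OCCO2)[C@@H](C)C=C(O[Si](CC)(CC)CC)CC(C)(C)O[Si](CC)(CC)CC | intermediate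
17 | (5RS,6R)-5-chloro-2-methyl-6-{2-[(3-methylfuran-2-yl)methyl]-1,3-dioxolan-2-yl}-2-(triethylsilyloxy)heptan-4-one; one C5 epimer drawn, both are formed and used | Cc1ccoc1CC2(OCCO2)[C@@H](C)[C@H](Cl)C(=O)CC(C)(C)O[Si](CC)(CC)CC | intermediate
18 | W-shaped 2-oxidoallyl cation C5–C6–C7 from 17 | Cc1ccoc1CC2(OCCO2)[C@@H](C)[CH+]/C([O-])=C/C(C)(C)O[Si](CC)(CC)CC | intermediate
19 | (4βH,5αH,7αH)-1α,8α-epoxy-3,3-(ethylenedioxy)-11-(triethylsilyloxy)guai-9-en-6-one | O1[C@H]2C=C(C)[C@@]13CC4(OCCO4)[C@@H](C)[C@@H]3C(=O)[C@@H]2C(C)(C)O[Si](CC)(CC)CC | intermediate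
20 | (4βH,5αH,7αH)-1α,8α-epoxy-3,3-(ethylenedioxy)-11-(triethylsilyloxy)guai-9-en-6β-ol | O1[C@H]2C=C(C)[C@@]13CC4(OCCO4)[C@@H](C)[C@@H]3[C@H](O)[C@@H]2C(C)(C)O[Si](CC)(CC)CC | intermediate
21 | (4βH,5αH,7αH,10αH)-3,3-(ethylenedioxy)-11-(triethylsilyloxy)guai-8-ene-1α,6β-diol | C1=C[C@H](C)[C@]2(O)CC3(OCCO3)[C@@H](C)[C@@H]2[C@H](O)[C@@H]1C(C)(C)O[Si](CC)(CC)CC | intermediate
22 | 6-O-(dimethylsilyl) ether of 21 | C1=C[C@H](C)[C@]2(O)CC3(OCCO3)[C@@H](C)[C@@H]2[C@H](O[SiH](C)C)[C@@H]1C(C)(C)O[Si](CC)(CC)CC | intermediate
23 | (4βH,5αH,7αH,10αH)-3,3-(ethylenedioxy)-6β-O,8β-C-(dimethylsilanediyl)-11-(triethylsilyloxy)guaian-1α-ol | [C@@H]14C[C@H](C)[C@]2(O)CC3(OCCO3)[C@@H](C)[C@@H]2[C@H](O[Si]4(C)C)[C@@H]1C(C)(C)O[Si](CC)(CC)CC | intermediate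
24 | (4βH,5αH,7αH,8αH,10αH)-3,3-(ethylenedioxy)guaiane-1α,6β,8β,11-tetraol | O[C@@H]1C[C@H](C)[C@]2(O)CC3(OCCO3)[C@@H](C)[C@@H]2[C@H](O)[C@@H]1C(C)(C)O | intermediate
25 | angelic acid, (Z)-2-methylbut-2-enoic acid | C/C=C(/C)C(=O)O | starting material
26 | (Z)-2-methylbut-2-enoic 2,4,6-trichlorobenzoic anhydride | C/C=C(/C)C(=O)OC(=O)c1c(Cl)cc(Cl)cc1Cl | intermediate
27 | 8-O-angelate of 24 | C/C=C(/C)C(=O)O[C@@H]1C[C@H](C)[C@]2(O)CC3(OCCO3)[C@@H](C)[C@@H]2[C@H](O)[C@@H]1C(C)(C)O | intermediate
28 | 6-O-triethylsilyl ether of 27 | C/C=C(/C)C(=O)O[C@@H]1C[C@H](C)[C@]2(O)CC3(OCCO3)[C@@H](C)[C@@H]2[C@H](O[Si](CC)(CC)CC)[C@@H]1C(C)(C)O | intermediate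
29 | 11-O-acetate of 28 | C/C=C(/C)C(=O)O[C@@H]1C[C@H](C)[C@]2(O)CC3(OCCO3)[C@@H](C)[C@@H]2[C@H](O[Si](CC)(CC)CC)[C@@H]1C(C)(C)OC(C)=O | intermediate
30 | (4βH,5αH,7αH,10αH)-11-acetoxy-8β-angeloyloxy-1α,6β-dihydroxyguaian-3-one | C/C=C(/C)C(=O)O[C@@H]1C[C@H](C)[C@]2(O)CC(=O)[C@@H](C)[C@@H]2[C@H](O)[C@@H]1C(C)(C)OC(C)=O | intermediate
31 | 1,6-bis-O-trimethylsilyl ether and 3-trimethylsilyl enol ether (C3=C4) of 30 | C/C=C(/C)C(=O)O[C@@H]1C[C@H](C)[C@]2(O[Si](C)(C)C)CC(O[Si](C)(C)C)=C(C)[C@@H]2[C@H](O[Si](C)(C)C)[C@@H]1C(C)(C)OC(C)=O | intermediate
32 | 11-acetoxy-8β-angeloyloxy-1α,6β-dihydroxy-10αH-guai-4-en-3-one (CNP0273287.1) | C/C=C(/C)C(=O)O[C@@H]1C[C@H](C)[C@]2(O)CC(=O)C(C)=C2[C@H](O)[C@@H]1C(C)(C)OC(C)=O | target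

## Step count and least certain steps

Total: 22 steps (12 before the key step, the key step, 9 after it). Longest linear sequence: 20 steps (1 → 2 → 4 → 7 → 8 → 9 → 10 → 11 → 15 → 16 → 17 → 19 → 20 → 21 → 23 → 24 → 27 → 28 → 29 → 30 → 32); 19 steps from 5.

**Step 13 (key step).** The proton to be removed sits on the neopentylic C7, so ionisation may be slow and Favorskii rearrangement or solvent capture of the cation may compete. The facial bias from C4 may also be too small, giving the diastereomeric tricycle as well. The fallback changes how the cation is made; it sets out from 11 and comes back at 19. 11 is lithiated as in step 10 and added to N-methoxy-N,3-dimethylbut-2-enamide to give the enone (6S)-2-methyl-6-{2-[(3-methylfuran-2-yl)methyl]-1,3-dioxolan-2-yl}hept-2-en-4-one F1. Alkaline H2O2 (Weitz–Scheffer epoxidation) converts it into the 3,3-dimethyloxiranyl ketone F2 (both epoxide configurations). Et3SiOTf with Et3N gives the epoxy enol silane F3; enolisation is possible only toward C5. A catalytic amount of Et3SiOTf in CH2Cl2 at –78 °C should then open the silylated epoxide to the same C5–C6–C7 allyl cation, now with C11–OSiEt3 formed in the ionisation, and the intramolecular (4+3) cycloaddition of this epoxy enol silane should close to 19 without base and without any enolisation toward C7.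

**Step 15.** Hydrometalation of a trisubstituted alkene next to a fully substituted bridgehead may be sluggish, and reductive opening of the dioxolane by the aluminium hydride may set in at the temperature needed for the β-elimination. The fallback sets out from 20 and comes back at 21. Palladium-catalysed hydrostannation (Bu3SnH, Pd(OH)2/C, THF) should give the exo C9 stannane F4 (tin on C9 and hydrogen on C10, both on the bridge face). MeLi in THF then effects tin–lithium exchange, and the C9 lithium compound eliminates the C8–O bond at low temperature, with no aluminium Lewis acid present.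

**Step 16.** Insertion into the internal ring alkene may be slow, and dehydrogenative silylation involving the free tertiary C1 hydroxyl may divert the Si–H group. The fallback sets out from 21 and comes back at 24. The C6 hydroxyl is converted into its tert-butyl carbonate F5 (Boc2O, 4-(dimethylamino)pyridine). IBr in toluene at –80 °C should give the six-membered iodo carbonate F6 by attack of the carbonate oxygen on C8 from the β face, with iodine on C9 α. Bu3SnH with azobisisobutyronitrile removes the iodine to give the cyclic carbonate F7. K2CO3 in MeOH frees the diol as the C11 silyl ether F8, and Bu4NF gives 24.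

**Step 18.** The two secondary hydroxyls may not be discriminated well enough, which would give C6 and bis-acylated products; some isomerisation of the angelate to the tiglate is also possible. The fallback removes the need for discrimination; it sets out from 21 and comes back at 28. Bu4NF gives the triol F9. Et3SiCl with imidazole silylates the only secondary hydroxyl to give the C6 silyl ether F10. (HMe2Si)2NH at 60 °C silylates the C11 hydroxyl and the platinum catalyst of step 16 closes the oxasilolane F11 through C11–O–Si–C8, again on the β face. H2O2, KF and KHCO3 give the diol F12, in which C8–OH is the only secondary hydroxyl. Angeloylation as in step 18 then gives 28.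

**Step 22.** Enolisation toward C2 may be followed by loss of the C1 oxygen (β-elimination from the enol ether or the palladium enolate), and β-hydride elimination may go to the C4 methyl and give the exocyclic alkene. The fallback sets out from 29 and comes back at 32. Transketalisation with I2 (cat.) in acetone removes the dioxolane and should keep the C6 silyl ether, giving the ketone F13. IBX in DMSO at 70 °C dehydrogenates it to the enone F14; desaturation can only run toward C5 because C1 carries no hydrogen, and the blocked C6 oxygen cannot be oxidised. HF·pyridine then removes the silyl ether to give 32.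

## Further compounds

F1 | step 13 | (6S)-2-methyl-6-{2-[(3-methylfuran-2-yl)methyl]-1,3-dioxolan-2-yl}hept-2-en-4-one | Cc1ccoc1CC2(OCCO2)[C@@H](C)CC(=O)C=C(C)C
F2 | step 13 | (4S)-1-(3,3-dimethyloxiran-2-yl)-4-{2-[(3-methylfuran-2-yl)methyl]-1,3-dioxolan-2-yl}pentan-2-one... written as its ketone: 3,3-dimethyloxiran-2-yl (3S)-3-{2-[(3-methylfuran-2-yl)methyl]-1,3-dioxolan-2-yl}butyl ketone, both epoxide configurations | Cc1ccoc1CC2(OCCO2)[C@@H](C)CC(=O)C3OC3(C)C
F3 | step 13 | triethylsilyl enol ether (toward C5) of F2, E/Z mixture | Cc1ccoc1CC2(OCCO2)[C@@H](C)C=C(O[Si](CC)(CC)CC)C3OC3(C)C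
F4 | step 15 | (4βH,5αH,7αH,10αH)-1α,8α-epoxy-3,3-(ethylenedioxy)-9α-(tributylstannyl)-11-(triethylsilyloxy)guaian-6β-ol | O1[C@H]2[C@@H]([Sn](CCCC)(CCCC)CCCC)[C@H](C)[C@@]13CC4(OCCO4)[C@@H](C)[C@@H]3[C@H](O)[C@@H]2C(C)(C)O[Si](CC)(CC)CC
F5 | step 16 | 6-O-(tert-butoxycarbonyl) derivative of 21 | C1=C[C@H](C)[C@]2(O)CC3(OCCO3)[C@@H](C)[C@@H]2[C@H](OC(=O)OC(C)(C)C)[C@@H]1C(C)(C)O[Si](CC)(CC)CC
F6 | step 16 | 6β,8β-cyclic carbonate with 9α-iodine, 3,3-(ethylenedioxy)-11-(triethylsilyloxy)guaian-1α-ol series | O=C1O[C@@H]2[C@@H](I)[C@H](C)[C@]3(O)CC4(OCCO4)[C@@H](C)[C@@H]3[C@H](O1)[C@@H]2C(C)(C)O[Si](CC)(CC)CC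
F7 | step 16 | 6β,8β-cyclic carbonate of 3,3-(ethylenedioxy)-11-(triethylsilyloxy)guaiane-1α,6β,8β-triol | O=C1O[C@@H]2C[C@H](C)[C@]3(O)CC4(OCCO4)[C@@H](C)[C@@H]3[C@H](O1)[C@@H]2C(C)(C)O[Si](CC)(CC)CC
F8 | step 16 | 11-O-triethylsilyl ether of 24 | O[C@@H]1C[C@H](C)[C@]2(O)CC3(OCCO3)[C@@H](C)[C@@H]2[C@H](O)[C@@H]1C(C)(C)O[Si](CC)(CC)CC
F9 | step 18 | (4βH,5αH,7αH,10αH)-3,3-(ethylenedioxy)guai-8-ene-1α,6β,11-triol | C1=C[C@H](C)[C@]2(O)CC3(OCCO3)[C@@H](C)[C@@H]2[C@H](O)[C@@H]1C(C)(C)O
F10 | step 18 | 6-O-triethylsilyl ether of F9 | C1=C[C@H](C)[C@]2(O)CC3(OCCO3)[C@@H](C)[C@@H]2[C@H](O[Si](CC)(CC)CC)[C@@H]1C(C)(C)O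
F11 | step 18 | oxasilolane through C11–O–SiMe2–C8 (silicon β on C8) with 6β-triethylsilyloxy and 1α-hydroxyl | [C@@H]14C[C@H](C)[C@]2(O)CC3(OCCO3)[C@@H](C)[C@@H]2[C@H](O[Si](CC)(CC)CC)[C@@H]1C(C)(C)O[Si]4(C)C
F12 | step 18 | 6-O-triethylsilyl ether of 24 | O[C@@H]1C[C@H](C)[C@]2(O)CC3(OCCO3)[C@@H](C)[C@@H]2[C@H](O[Si](CC)(CC)CC)[C@@H]1C(C)(C)O
F13 | step 22 | 6-O-triethylsilyl ether of 30 | C/C=C(/C)C(=O)O[C@@H]1C[C@H](C)[C@]2(O)CC(=O)[C@@H](C)[C@@H]2[C@H](O[Si](CC)(CC)CC)[C@@H]1C(C)(C)OC(C)=O
F14 | step 22 | 6-O-triethylsilyl ether of 32 | C/C=C(/C)C(=O)O[C@@H]1C[C@H](C)[C@]2(O)CC(=O)C(C)=C2[C@H](O[Si](CC)(CC)CC)[C@@H]1C(C)(C)OC(C)=O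
A1 | alternative 1 | 8β,11-diacetoxy-6β-(tert-butyldimethylsilyloxy)eudesma-1,4-dien-3-one (10β-methyl) | CC(=O)O[C@@H]1C[C@@]2(C)C=CC(=O)C(C)=C2[C@H](O[Si](C)(C)C(C)(C)C)[C@@H]1C(C)(C)OC(C)=O
A2 | alternative 1 | 8β,10α,11-triacetoxy-6β-(tert-butyldimethylsilyloxy)-1αH-guai-4-en-3-one | CC(=O)O[C@@H]1C[C@@](C)(OC(C)=O)[C@@H]2CC(=O)C(C)=C2[C@H](O[Si](C)(C)C(C)(C)C)[C@@H]1C(C)(C)OC(C)=O
A3 | alternative 2 | 8-[(E)-ethylidene]-6-methyl-7-methylene-1,4-dioxaspiro[4.4]nonane (one C6 configuration) | C/C=C1\CC2(OCCO2)[C@@H](C)C1=C
A4 | alternative 2 | methyl 3-(tert-butyldimethylsilyloxy)-2-diazobut-3-enoate | COC(=O)C(=[N+]=[N-])C(=C)O[Si](C)(C)C(C)(C)C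
A5 | alternative 2 | bicyclic cycloheptadiene with C7 methyl ester, C8 silyl enol ether, C1=C5 and C3 dioxolane | COC(=O)C1=C(O[Si](C)(C)C(C)(C)C)C[C@H](C)C2=C(C1)[C@H](C)C3(OCCO3)C2
A6 | alternative 3 | cyclohepta[b]furan with 2,3-dimethylfuran ring, 6β-(tert-butyldimethylsilyloxy), 7β-(2-acetoxypropan-2-yl), 8β-(triethylsilyloxy) and 10β-methyl | CC[Si](CC)(CC)O[C@@H]1C[C@H](C)c2oc(C)c(C)c2[C@H](O[Si](C)(C)C(C)(C)C)[C@@H]1C(C)(C)OC(C)=O
A7 | alternative 3 | cis-enedione from A6 (C1 ring ketone, C4=C5, C3 methyl ketone) | CC[Si](CC)(CC)O[C@@H]1C[C@H](C)C(=O)/C(=C(/C)C(C)=O)[C@H](O[Si](C)(C)C(C)(C)C)[C@@H]1C(C)(C)OC(C)=O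
A8 | alternative 3 | 11-acetoxy-6β-(tert-butyldimethylsilyloxy)-1α-hydroxy-8β-(triethylsilyloxy)-10αH-guai-4-en-3-one | CC[Si](CC)(CC)O[C@@H]1C[C@H](C)[C@]2(O)CC(=O)C(C)=C2[C@H](O[Si](C)(C)C(C)(C)C)[C@@H]1C(C)(C)OC(C)=O
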